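**Retrosynthetic overview**
1. Target 14 ⇐ oxolane 13 by removing two silyl ethers.
2. Oxolane ring of 13 ⇐ oxygen-atom insertion into the benzylic C–C bond of cyclobutane 10 (ring expansion, the key step; it sets C2/C5 and keeps C3/C4 cis).
3. Cyclobutane 10 ⇐ [2+2] photocycloaddition of stilbene 6 with maleic anhydride 7 (fixes the cis pair of CH2O carbons), then reduction and silylation.
4. Stilbene 6 ⇐ McMurry coupling of syringaldehyde 5 ⇐ p-cresol 1 by bromination/oxidation and copper-catalysed methoxylation.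
5. Ring order: arene (bought) → cyclobutane → oxolane (last).

Assumption: the target SMILES describes a meso compound, (2R,3S,4R,5S) with a mirror plane through O1 and the C3–C4 midpoint, so it has no enantiomer; chiral intermediates are carried as racemates.

**Step 1**
Reactants: 1 p-cresol
Product: 4 3,5-dibromo-4-hydroxybenzaldehyde, via 2,6-dibromo-4-methylphenol 2 (not isolated), via 2,6-dibromo-4-(dibromomethyl)phenol 3 (not isolated)
Conditions: Br2 (2 equiv), o-dichlorobenzene, 30 °C; Br2 (2 equiv), 160 °C; H2O, 100 °C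
Reagents that add atoms: bromine, BrBr; water, O
Why: Electrophilic ortho,ortho-dibromination of the phenol, then radical side-chain dibromination and hydrolysis of the benzal bromide (the established one-pot p-cresol process); no stereocentre.

**Step 2**
Reactants: 4 3,5-dibromo-4-hydroxybenzaldehyde
Product: 5 syringaldehyde
Conditions: NaOMe (4 equiv), CuCl (10 mol %), DMF–MeOH, 110 °C; aq. HCl work-up
Reagents that add atoms: sodium methoxide, [Na+].[O-]C
Why: Copper-catalysed Ullmann-type methoxylation of both aryl bromides ortho to the phenoxide, the standard route to syringaldehyde.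

**Step 3**
Reactants: 5 syringaldehyde (2 equiv)
Product: 6 (E)-4,4'-dihydroxy-3,3',5,5'-tetramethoxystilbene
Conditions: TiCl4 (3 equiv), Zn (6 equiv), THF, reflux; aq. HCl work-up
Reagents that add atoms: none
Why: McMurry reductive homocoupling on low-valent titanium (pinacol coupling then deoxygenation) gives the E-alkene, the phenols riding through as titanium phenoxides.

**Step 4**
Reactants: 6 (E)-4,4'-dihydroxy-3,3',5,5'-tetramethoxystilbene; 7 maleic anhydride
Product: 8 rac-6,7-trans-6,7-bis(4-hydroxy-3,5-dimethoxyphenyl)-3-oxabicyclo[3.2.0]heptane-2,4-dione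
Conditions: hν (350–365 nm), 1,4-dioxane, N2, 20 °C
Reagents that add atoms: none
Why: Exciplex (charge-transfer) [2+2] photocycloaddition of the electron-rich stilbene singlet to the electron-poor alkene, run with 7 in excess (the surplus is recovered unchanged) to outpace stilbene dimerisation; the anhydride ring forces the two future CH2OH carbons cis, and the aryl configuration (trans from the E-alkene) does not matter because both benzylic centres are erased in step 7.

**Step 5**
Reactants: 8 cyclobutane anhydride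
Product: 9 rac-[3,4-trans-3,4-bis(4-hydroxy-3,5-dimethoxyphenyl)cyclobutane-1,2-cis-diyl]dimethanol
Conditions: LiAlH4 (6 equiv), THF, 0 °C to reflux; aq. KNaC4H4O6 work-up
Reagents that add atoms: none
Why: Hydride reduction of a cyclic anhydride to the 1,4-diol; the cis relationship of the two CH2OH groups is held by the ring fusion and no stereocentre is touched.

**Step 6**
Reactants: 9 cyclobutane diol
Product: 10 bis(tert-butyldiphenylsilyl) ether of 9 (both CH2OH silylated; phenols free)
Conditions: TBDPSCl (2.1 equiv), imidazole (4 equiv), CH2Cl2–DMF, −20 to 0 °C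
Reagents that add atoms: tert-butyl(chloro)diphenylsilane, CC(C)(C)[Si](Cl)(c1ccccc1)c1ccccc1
Why: Chemoselective silylation, since primary alcohols should react with the bulky silyl chloride much faster than the hindered 2,6-dimethoxyphenols; the silyl ethers are needed because free CH2OH groups would trap the quinone methides of step 7 as the isomeric 2-aryl-4-(hydroxybenzyl)oxolane.

**Step 7**
Reactants: 10 bis-silyl ether of the cyclobutane diol
Product: 13 meso-(2R,3S,4R,5S)-2,5-bis(4-hydroxy-3,5-dimethoxyphenyl)-3,4-bis[(tert-butyldiphenylsilyloxy)methyl]oxolane, via bis(quinone methide) 11 (not isolated), via quinone methide benzylic alcohol 12 (not isolated)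
Conditions: FeCl3·6H2O (2.2 equiv), acetone–H2O 9:1, 0.02 M, 0 °C, then 40 °C
Reagents that add atoms: water, O
Why: Proposed new method: oxidative oxygen-atom insertion into the benzylic C–C bond of a 1,2-bis(4-hydroxyaryl)cyclobutane (ring expansion of cyclobutane to oxolane), in which FeCl3 oxidises a syringyl phenol to its phenoxyl radical, the strained bond between the two benzylic carbons breaks by β-scission (about 26 kcal/mol of ring strain released) to a quinone methide plus a p-hydroxybenzyl radical, a second electron transfer gives the meso bis(quinone methide) 11, water adds 1,6 to give 12 and its new benzylic hydroxyl adds 1,6 to the second quinone methide (5-exo) to close the ring; the HCl set free lets the p-hydroxybenzylic C–O bonds ionise reversibly, so C2 and C5 settle with each aryl trans to its neighbouring CH2OSi group (hence the aryls cis), while the C3/C4 cis relationship is inherited from the cyclobutane; the closest known reactions are the radical-cation cleavage of 1,2-diarylcyclobutanes and the water capture of 8–8′-linked bis(quinone methides) in biomimetic oxidative lignan synthesis.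

**Step 8**
Reactants: 13 bis-silyl oxolane
Product: 14 meso-[(2R,3S,4R,5S)-2,5-bis(4-hydroxy-3,5-dimethoxyphenyl)oxolane-3,4-diyl]dimethanol (target)
Conditions: Bu4NF (3 equiv), AcOH (3 equiv), THF, 20 °C
Reagents that add atoms: none
Why: Fluoride cleavage of the two primary silyl ethers under acetic acid buffering, too mild to ionise the phenolic benzylic ethers, so the four stereocentres and the 2,5-ether linkage are untouched.

**Compound list**
1 | p-cresol (4-methylphenol) | Cc1ccc(O)cc1 | starting material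
2 | 2,6-dibromo-4-methylphenol | Cc1cc(Br)c(O)c(Br)c1 | intermediate (not isolated)
3 | 2,6-dibromo-4-(dibromomethyl)phenol | BrC(Br)c1cc(Br)c(O)c(Br)c1 | intermediate (not isolated)
4 | 3,5-dibromo-4-hydroxybenzaldehyde | O=Cc1cc(Br)c(O)c(Br)c1 | intermediate
5 | syringaldehyde (4-hydroxy-3,5-dimethoxybenzaldehyde) | COc1cc(C=O)cc(OC)c1O | intermediate
6 | (E)-4,4'-dihydroxy-3,3',5,5'-tetramethoxystilbene | COc1cc(/C=C/c2cc(OC)c(O)c(OC)c2)cc(OC)c1O | intermediate
7 | maleic anhydride | O=C1OC(=O)C=C1 | starting material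
8 | rac-6,7-trans-6,7-bis(4-hydroxy-3,5-dimethoxyphenyl)-3-oxabicyclo[3.2.0]heptane-2,4-dione (cis ring fusion) | O=C1OC(=O)[C@@H]2[C@H]1[C@@H](c3cc(OC)c(O)c(OC)c3)[C@@H]2c4cc(OC)c(O)c(OC)c4 | intermediate
9 | rac-[3,4-trans-3,4-bis(4-hydroxy-3,5-dimethoxyphenyl)cyclobutane-1,2-cis-diyl]dimethanol | OC[C@H]1[C@@H](CO)[C@@H](c2cc(OC)c(O)c(OC)c2)[C@@H]1c3cc(OC)c(O)c(OC)c3 | intermediate
10 | bis(tert-butyldiphenylsilyl) ether of 9 (CH2O–Si twice, phenols free) | CC(C)(C)[Si](c1ccccc1)(c1ccccc1)OC[C@H]1[C@@H](CO[Si](c2ccccc2)(c2ccccc2)C(C)(C)C)[C@@H](c3cc(OC)c(O)c(OC)c3)[C@@H]1c4cc(OC)c(O)c(OC)c4 | intermediate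
11 | meso-(2R,3S)-1,4-bis(tert-butyldiphenylsilyloxy)-2,3-bis[(3,5-dimethoxy-4-oxocyclohexa-2,5-dien-1-ylidene)methyl]butane | CC(C)(C)[Si](c1ccccc1)(c1ccccc1)OC[C@H](C=C1C=C(OC)C(=O)C(OC)=C1)[C@@H](CO[Si](c1ccccc1)(c1ccccc1)C(C)(C)C)C=C1C=C(OC)C(=O)C(OC)=C1 | intermediate (not isolated)
12 | mono-hydrate of 11: one quinone methide converted into ArCH(OH), both carbinol epimers | CC(C)(C)[Si](c1ccccc1)(c1ccccc1)OC[C@H](C(O)c1cc(OC)c(O)c(OC)c1)[C@@H](CO[Si](c1ccccc1)(c1ccccc1)C(C)(C)C)C=C1C=C(OC)C(=O)C(OC)=C1 | intermediate (not isolated)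
13 | meso-(2R,3S,4R,5S)-2,5-bis(4-hydroxy-3,5-dimethoxyphenyl)-3,4-bis[(tert-butyldiphenylsilyloxy)methyl]oxolane | COc1cc([C@H]2O[C@@H](c3cc(OC)c(O)c(OC)c3)[C@H](CO[Si](c4ccccc4)(c4ccccc4)C(C)(C)C)[C@@H]2CO[Si](c5ccccc5)(c5ccccc5)C(C)(C)C)cc(OC)c1O | intermediate
14 | meso-[(2R,3S,4R,5S)-2,5-bis(4-hydroxy-3,5-dimethoxyphenyl)oxolane-3,4-diyl]dimethanol | COc1cc([C@H]2O[C@@H](c3cc(OC)c(O)c(OC)c3)[C@H](CO)[C@@H]2CO)cc(OC)c1O | target

**Step count**
Total steps: 8. Longest linear sequence: 8 (from 1).

**Three steps most likely to fail**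

Step 7 (the proposed new step). The phenoxyl radicals may lose the cyclobutyl benzylic hydrogen instead of cleaving the ring. Full cycloreversion to a sinapyl ether would leak into the 3,4-trans series. Prolonged acid could give desilylative closure onto a CH2O oxygen or aryltetralin formation. The fallback uses known chemistry and runs from 10 back to 13. Acetylation of both phenols (Ac2O, pyridine) gives the bis(aryl acetate) F1. Photo-oxygenation sensitised by 9,10-dicyanoanthracene (O2, hν, MeCN; electron-transfer cleavage of the 1,2-diarylcyclobutane with O2 capture) gives the 3,6-diaryl-1,2-dioxane F2. PPh3 in toluene at 80 °C removes one oxygen and contracts the ring to the oxolane diacetate F3, formed as C2/C5 epimers (the one matching 13 is drawn). K2CO3 in MeOH then cleaves the acetates, and brief treatment with HCl in aqueous acetone equilibrates the benzylic centres to give 13.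

Step 4. E/Z isomerisation, stilbene self-dimerisation or charge-transfer copolymerisation with maleic anhydride may outrun the cross cycloaddition. The fallback avoids the cyclobutane altogether and runs from 6 to 14. Acetylation gives the stilbene diacetate F4, and dimethyldioxirane in acetone gives the trans-oxirane F5. Irradiation with 9,10-dicyanoanthracene in the presence of maleic anhydride 7 opens the oxirane to its carbonyl ylide, whose [3+2] cycloaddition gives the 2,5-cis-diaryl oxolane anhydride as the exo adduct F6 beside the endo adduct F7, which is separated. LiAlH4 reduces the anhydride of F6 and cleaves both aryl acetates, giving 14 directly.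

Step 6. The phenols may be silylated competitively. The fallback runs from 9 to 10: exhaustive silylation (TBDPSCl 4.5 equiv, imidazole, DMF, 40 °C) gives the tetrasilyl ether F8, and K2CO3 in MeOH, which cleaves only the two aryl silyl ethers, returns 10.

**Further compounds**
F1 | step 7 | bis(aryl acetate) of 10 | CC(C)(C)[Si](c1ccccc1)(c1ccccc1)OC[C@H]1[C@@H](CO[Si](c2ccccc2)(c2ccccc2)C(C)(C)C)[C@@H](c3cc(OC)c(OC(C)=O)c(OC)c3)[C@@H]1c4cc(OC)c(OC(C)=O)c(OC)c4
F2 | step 7 | 3,6-bis(4-acetoxy-3,5-dimethoxyphenyl)-4,5-cis-bis[(tert-butyldiphenylsilyloxy)methyl]-1,2-dioxane (isomer with each aryl trans to its neighbour drawn) | CC(=O)Oc1c(OC)cc(cc1OC)[C@H]2OO[C@@H](c3cc(OC)c(OC(C)=O)c(OC)c3)[C@H](CO[Si](c4ccccc4)(c4ccccc4)C(C)(C)C)[C@@H]2CO[Si](c5ccccc5)(c5ccccc5)C(C)(C)C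
F3 | step 7 | diacetate of 13 | COc1cc([C@H]2O[C@@H](c3cc(OC)c(OC(C)=O)c(OC)c3)[C@H](CO[Si](c4ccccc4)(c4ccccc4)C(C)(C)C)[C@@H]2CO[Si](c5ccccc5)(c5ccccc5)C(C)(C)C)cc(OC)c1OC(C)=O
F4 | step 4 | (E)-4,4'-diacetoxy-3,3',5,5'-tetramethoxystilbene | COc1cc(/C=C/c2cc(OC)c(OC(C)=O)c(OC)c2)cc(OC)c1OC(C)=O
F5 | step 4 | rac-trans-2,3-bis(4-acetoxy-3,5-dimethoxyphenyl)oxirane | CC(=O)Oc1c(OC)cc(cc1OC)[C@H]2O[C@@H]2c3cc(OC)c(OC(C)=O)c(OC)c3
F6 | step 4 | exo adduct, 4,6-bis(4-acetoxy-3,5-dimethoxyphenyl)tetrahydrofuro[3,4-c]furan-1,3-dione with the aryls cis to each other and trans to the anhydride ring | CC(=O)Oc1c(OC)cc(cc1OC)[C@H]2O[C@@H](c3cc(OC)c(OC(C)=O)c(OC)c3)[C@@H]4C(=O)OC(=O)[C@H]24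
F7 | step 4 | endo (all-cis) isomer of F6 | CC(=O)Oc1c(OC)cc(cc1OC)[C@H]2O[C@@H](c3cc(OC)c(OC(C)=O)c(OC)c3)[C@H]4C(=O)OC(=O)[C@@H]24
F8 | step 6 | tetrakis(tert-butyldiphenylsilyl) ether of 9 | CC(C)(C)[Si](c1ccccc1)(c1ccccc1)OC[C@H]1[C@@H](CO[Si](c2ccccc2)(c2ccccc2)C(C)(C)C)[C@@H](c3cc(OC)c(O[Si](c5ccccc5)(c5ccccc5)C(C)(C)C)c(OC)c3)[C@@H]1c4cc(OC)c(O[Si](c6ccccc6)(c6ccccc6)C(C)(C)C)c(OC)c4
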